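The readings are simulated on assumed constants; noise was put on by code.

Which flask holds more monomer in chains after 2.0 d on equal charges: south-east at 10 °C or south at 40 °C?

| setting | larch | maple | oak | south-east | south |
|---|---|---|---|---|---|
| solid monomer | 0.050 M | 0.050 M | 0.050 M | 0.050 M | 0.050 M |
| transfer agent | 0.015 M | 0.015 M | 0.030 M | 0.0150 M | 0.0150 M |
| initiator | 0.12 mM | 0.19 mM | 0.25 mM | 0.25 mM | 0.25 mM |
| temperature | 5 °C | 25 °C | 5 °C | 10 °C | 40 °C |
| remark | run made earlier | run made earlier | run made earlier |  |  |
| time |  |  |  | 2.0 d | 2.0 d |

| run | time / h | monomer in chains / % | solid monomer / % |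
|---|---|---|---|
| larch | 6.00 | 2.7 | 19.8 |
| larch | 12.0 | 8.8 | 9.5 |
| larch | 15.0 | 14.2 | 3.9 |
| larch | 25.0 | 28.6 | 0.4 |
| larch | 30.0 | 35.1 | 0 |
| maple | 3.00 | 5.1 | 37.6 |
| maple | 6.00 | 22.5 | 8.6 |
| maple | 8.00 | 35.1 | 0 |
| maple | 12.0 | 49.2 | 0 |
| maple | 15.0 | 55.5 | 0.2 |
| oak | 6.00 | 3.4 | 19.5 |
| oak | 12.0 | 16.9 | 3.8 |
| oak | 15.0 | 24.1 | 0 |
| oak | 25.0 | 47.1 | 0.9 |
| oak | 30.0 | 54.5 | 0 |

(standard deviation of a reading: 0.5 percentage points)

- as a solid, counted per litre of solution: solid monomer
- the analysis behind the earlier runs scatters by 0.5 percentage points, standard deviation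
- steps under discussion: free monomer + initiator -> living end + monomer in chains; free monomer + living end -> monomer in chains + living end; monomer in chains -> over-reaction product; living end + transfer agent -> dead chain; solid monomer <-> free monomer
- at the start none of the solid monomer is in solution

1. the best flask by amount of monomer in chains, in percent of the solid monomer charged; "all alike" if 1.5 percentage points covers them all (south-east / south / all alike)
2. amount of monomer in chains at the end, in percent of the solid monomer charged, south-east
3. amount of monomer in chains at the end, in percent of the solid monomer charged, south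

Over-reaction product lies beyond the chains, so a flask need not end full of chains, and the question becomes how long they stand exposed. The maple run at 25 °C gives a first reading. Take g, the pseudo-first-order coefficient of the pool not yet in chains. In maple it reads 0.0612 h⁻¹ from 8.00 h to 12.0 h, but 0.0441 h⁻¹ from 12.0 h to 15.0 h. So g sags, and its fractional rate of fall, taken between the midpoints of the two spans, reads 0.0936 h⁻¹; this sag coefficient s, a reading carrying the scatter, may hold dying ends too.

My own reckoning takes s as chain loss and as a floor for a hotter flask. A chain then survives time t with the fraction exp(−s·t), which for south over 2.0 d is 1.12%. South-east is colder than maple, so s can't be applied there, but I expect it to come out ahead.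

The forecast also names south-east, with 72% there and 6% in south, and it hedges: “If the sag is instead dying ends, south would keep up to about 45%.” My figure for south lies lower.

The flasks give 80.8% in south-east, far more than the 0.713% in south.

    free monomer + initiator → living end + monomer in chains (k = 1.00 L mol⁻¹ min⁻¹, Ea = 64.0 kJ mol⁻¹)
    free monomer + living end → monomer in chains + living end, rate k2*[living end]*[free monomer] (k = 25.0 L mol⁻¹ min⁻¹, Ea = 39.0 kJ mol⁻¹)
    monomer in chains → over-reaction product (k = 0.00200 min⁻¹, Ea = 92.0 kJ mol⁻¹)
    living end + transfer agent → dead chain (kL = 0.190 L mol⁻¹ min⁻¹, Ea = 55.0 kJ mol⁻¹)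
    solid monomer ⇌ free monomer, rate k5*(cs5 - [free monomer]) while solid is left; crystals form when [free monomer] > cs5 (solubility = 43.0 mM, k = 0.00700 min⁻¹)
    (constants at 40 °C)

South ends so low mainly because monomer in chains is lost to over-reaction product: without that step, south holds 83.6%. Over its second day, south's chains fall at 0.113 h⁻¹, against maple's s of 0.0936 h⁻¹.

For the south flask left until 12 h, s gives a survival of 32.5%, so chains should still stand beside product. That flask holds 34.0% in chains and 42.2% as over-reaction product.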